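- I started from the amounts in the red flask: 0.010 M of D against 8.00 mM of L, or 0.800 L per D charged.

- red: D 0.010 M; L 8 mM; the very flask that is asked about, followed so far
- flask: D 0.010 M; L 8.00 mM; time 8.0 d

- red (time / d: Z / %): 0.333: 16; 0.833: 39; 1.67: 59; 2.50: 58; 4.00: 61; 5.00: 62

(scatter of a reading: 2 percentage points)

- Wednesday's: at 8.0 d add D, 50.0% of the amount charged, then wait 8.0 d
- Saturday's: at 8.0 d add L, 100% of the amount charged, then wait 8.0 d
- Friday's: change nothing and wait 8.0 d more

- additions leave the volume as it is
- the numbers in the tables scatter with a standard deviation of 2 percentage points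
- a reading or a percentage of Z counts all its forms, free or not

1. Z, in percent of the D first charged, at 8.0 d
2. which option adds most Z ("none" when 2 percentage points or less is all one gets) (Wednesday's / Saturday's / Friday's / none)
3. Z present, in percent of the D first charged, after Wednesday's
4. Z present, in percent of the D first charged, after Saturday's

- From 1.67 d on, 4 readings of Z in the red run averaged 60.0%, so I set w = 0.750, the L yield as read there: Z formed per L charged. On a repeat, I would watch where Z stops.
- Time: between 1.67 d and 5.00 d the readings of Z in the red run moved by 3 percentage points against a scatter of 2 points per reading, so I put "now" at 60.0% and expected no gain from Friday's.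
- D: the readings of Z in the red run levelled off with 40.0% of D not in Z, so I took L to be the limiting reagent and expected no gain from Wednesday's.
- L: at this w, I reckoned that Saturday's fresh dose could make 6.00 mM of Z, more than the 4.00 mM of D not in Z, so my ceiling for that option was 100%.
- The forecast gave 60.5% now, 61% after Wednesday's and 96% after Saturday's, below my ceiling, and chose Saturday's, saying “conversion should be nearly complete”.
- The flask gave 60.7% at 8.0 d, 60.7% after Wednesday's and 96.8% after Saturday's, which added 36 points.

    D + L → X (k = 13.0 M⁻¹ h⁻¹)
    X → Z (k = 0.120 h⁻¹)
    2 L → Q (k = 4.30 M⁻¹ h⁻¹)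
    J ⇌ Z, rate k4*(cs4 - [Z]) while solid is left; crystals form when [Z] > cs4 (solubility = 4.90 mM, k = 0.150 h⁻¹)

- At 8.00 d the red flask held 0% of its L, and the 2.00 mM that w leaves outside Z compares with 1.93 mM in Q, at two L each. In the flask with 0.025 M of D and the same L, w gives 24.0%, and Z stood at 28.7% at 8.00 d.

The runs stem from a simulated flask with made-up constants; scatter was added.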